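(The numbers in the tables come from a simulation for substances that don't exist; scatter was added.)

In the summer run the substrate lost more than the single product gained: at 12.0 min, 48.8 % had reacted and 17.2 % stood as single product.

| flask | substrate | partner | remark | time |
|---|---|---|---|---|
| summer | 1.5 M | 2.2 M | run made earlier |  |
| flask | 1.5 M | 1.50 M |  | 2.0 h |

- summer (time / min: substrate / %, single product / %): 3.00: 72.0, 15.6; 6.00: 61.4, 17.4; 10.0: 53.8, 17.9; 12.0: 51.2, 17.2

(each reading ± 1 percentage point)

* part of the substrate that has reacted at 2.0 h
* share of the unused partner that is free and not bound as idle adduct, at 2.0 h

- the earlier runs do not show how much of partner is bound; that part of a forecast is a guess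

I supposed that the missing material held further partner, so I reckoned with the partner price n, the partner taken per substrate reacted. With 2 partners in each missing substrate, that reading gave n = 1.65. With 3, which was my guess, it gave n = 2.30. I treated partner as the limiting reagent of the flask, taken up by 2.0 h, so that

reacted part = c(partner) / (n · c(substrate))

At n = 1 the ceiling stood at 100 %. The two prices narrowed this to an estimated range, resting on my guesses and on one scattered summer reading:

ceiling 60.7 %, floor 43.6 %

The free share I could not bracket from these runs.

The forecast gave 60 % reacted and 30 % free, saying “The flask has less partner and no excess”. Its first number lay inside my bracket, just under the ceiling .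

The flask gave 50.2 % reacted and 17.9 % free.

    substrate + partner → single product + released group (k = 0.00120 M⁻¹ s⁻¹)
    partner + single product → bis adduct + released group (k = 0.00420 M⁻¹ s⁻¹)
    partner + bis adduct → tris adduct + released group (k = 0.00280 M⁻¹ s⁻¹)
    partner + released group ⇌ idle adduct, settled at all times (K = 3.10 M⁻¹)

The flask's price, counted from its products at 2.0 h, was 1.98, and its reacted part lay inside the estimated range . In the flask the substrate stood at 50.2 % reacted because of the depletion of partner: 0.17 % of the charged partner was left unbound, and the same run without that depletion reached >99.9 %. In the neighbour flask with 0.38 M of partner, the summer price n = 1.65 gives 15.4 %. The computed result for that neighbour flask was 18.8 %, at a price of 1.35.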